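**Assumption:** the target has no stereocentres (it is achiral), so "single enantiomer" does not apply. The only selectivity issue is regiochemistry. All starting materials (3,4,5-trimethoxyphenol, methoxyacetic acid, anisic anhydride, sodium anisate, isovaleryl chloride, IBX) are commercial.

## Retrosynthesis
- The 8-O-isovalerate comes from the 7,8-diisovalerate by selective cleavage of the more labile 7-ester. The 7,8-diol comes from the C8–H of 5,7-dihydroxy-3,6,4'-trimethoxyflavone by **IBX ortho-hydroxylation of the 7-OH (key bold step)**. This means the five-oxygen A-ring is never built with differentiated O-substituents; C8 is the only free A-ring C–H.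
- The 5,7-dihydroxy-6-methoxy pattern comes from a 3,5,6,7,4'-pentamethoxyflavone by two orthogonal demethylations. BCl3 removes 5-OMe by carbonyl chelation. Thiolate removes 7-OMe because its phenoxide is the best leaving group (para to C=O).
- The pyranone ring is formed in one step by an Allan–Robinson condensation of an ω-methoxy-2-hydroxyacetophenone with anisic anhydride, which installs 3-OMe and the B ring together. The ketone comes from 3,4,5-trimethoxyphenol, which is mirror-symmetric, so its two ortho sites are equivalent.
- Ring order: the A ring is commercial, the C ring forms in Step 2, and the B ring enters as anisate.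

## Route

**Step 1**
Reactants: 1 (3,4,5-trimethoxyphenol); 2 (methoxyacetic acid)
Product: 3, 1-(2-hydroxy-4,5,6-trimethoxyphenyl)-2-methoxyethan-1-one
Conditions: 2 (1.5 equiv), BF3·OEt2, 90 °C, 3 h
Reagents that add atoms: methoxyacetic acid, COCC(=O)O
Why: BF3-promoted Friedel–Crafts/Fries-type C-acylation goes ortho to the free phenol. The two ortho positions are equivalent, so only one regioisomer forms, and it has the ring-closing OH next to C8–H.

**Step 2**
Reactants: 3; 4 (4-methoxybenzoic anhydride); 5 (sodium 4-methoxybenzoate)
Product: 6, 3,5,6,7,4'-pentamethoxyflavone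
Conditions: 4 (3 equiv), 5 (2 equiv), neat, 180 °C, 3 h; then KOH, EtOH, reflux, 30 min
Reagents that add atoms: 4-methoxybenzoic anhydride, COc1ccc(cc1)C(=O)OC(=O)c1ccc(OC)cc1
Why: Allan–Robinson condensation proceeds by O-aroylation, Baker–Venkataraman-type acyl transfer and cyclodehydration. The ω-OMe becomes C3-OMe, and KOH cleaves any enol-ester by-products. No stereocentre is formed.

**Step 3**
Reactants: 6
Product: 7, 5-hydroxy-3,6,7,4'-tetramethoxyflavone
Conditions: BCl3 (1.5 equiv), CH2Cl2, −78 → 0 °C, 2 h; then MeOH, aq. NaHCO3
Reagents that add atoms: none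
Why: BCl3 coordinates C4=O and delivers chloride to the methyl of the peri 5-OMe through a six-membered chelate (chelation-directed ether cleavage). The other OMe groups are not chelated.

**Step 4**
Reactants: 7
Product: 8, 5,7-dihydroxy-3,6,4'-trimethoxyflavone
Conditions: PhSH (1.2 equiv), K2CO3 (1.2 equiv), NMP, 120 °C, 4 h
Reagents that add atoms: none
Why: Nucleophilic SN2 demethylation favours the OMe whose phenoxide is most stabilised. That is the 7-OMe, para to C=O (phenol pKa about 7), rather than 6-OMe, 3-OMe or 4'-OMe. The 5-OH stays chelated, and the 7-phenoxide formed deactivates further cleavage.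

**Step 5**
Reactants: 8; 9 (IBX)
Product: 11, 5,7,8-trihydroxy-3,6,4'-trimethoxyflavone, via 10, the 7,8-o-quinone (not isolated)
Conditions: 9 (1.3 equiv), DMF, 25 °C, 1 h; then aq. Na2S2O4, 0 °C; extract under argon and use at once
Reagents that add atoms: IBX, O=C1OI(=O)(O)c2ccccc12 (supplies the C8 oxygen)
Why: IBX-mediated ortho-hydroxylation (Pettus/Quideau type). The 7-OH binds iodine(V) and delivers oxygen intramolecularly to the only free ortho carbon, C8, because C6 is blocked by OMe. The 5-OH is H-bonded and unreactive. Dithionite reduces the o-quinone 10 to the catechol 11.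

**Step 6**
Reactants: 11; 12 (isovaleryl chloride)
Product: 13, 5-hydroxy-3,6,4'-trimethoxyflavone-7,8-diyl diisovalerate
Conditions: 12 (2.5 equiv), pyridine, CH2Cl2, 0 °C → rt, 2 h
Reagents that add atoms: isovaleryl chloride, CC(C)CC(=O)Cl
Why: Schotten–Baumann-type acylation. It traps the oxidation-prone catechol, and the chelated 5-OH is not acylated under these mild conditions.

**Step 7**
Reactants: 13
Product: 14, target
Conditions: imidazole (2 equiv), MeOH–THF (1:1), 20 °C, 6–12 h, monitored by HPLC
Reagents that add atoms: none
Why: Imidazole-catalysed methanolysis cleaves the 7-ester selectively. It is an aryl ester of the much more acidic 7-phenol (a vinylogous acid), so it is the better acyl donor. Any acyl migration would favour the less acidic 8-O, the thermodynamically more stable ester. No stereocentre is involved.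

## Checks
- **Target match:** the A ring of 14 is 5-OH, 6-OMe, 7-OH, 8-O-isovalerate; the C ring has 3-OMe; the B ring has 4'-OMe. This matches the SMILES given.
- **Atom balance:**
  - Step 1: C9H12O4 + C3H6O3 − H2O = C12H16O6.
  - Step 2: C20H20O7, which has the 20 carbons of the pentamethoxyflavone.
  - Step 3 removes CH2, Step 4 removes CH2, Step 5 adds O, Step 6 adds two C5H8O, and Step 7 removes one C5H8O.
- **Functional-group survival:** 3-OMe, 4'-OMe, 6-OMe and the chromone C2=C3 survive every step. The 5-OH is chelated and survives Steps 4–7. The isovalerate is introduced after all demethylations.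
- **Stereochemistry:** there are no stereocentres to set or scramble.

## Compound list
1 | 3,4,5-trimethoxyphenol | COc1cc(O)cc(OC)c1OC | starting material
2 | methoxyacetic acid | COCC(=O)O | starting material
3 | 1-(2-hydroxy-4,5,6-trimethoxyphenyl)-2-methoxyethanone | COCC(=O)c1c(O)cc(OC)c(OC)c1OC | intermediate
4 | 4-methoxybenzoic anhydride | COc1ccc(cc1)C(=O)OC(=O)c1ccc(OC)cc1 | starting material
5 | sodium 4-methoxybenzoate | COc1ccc(cc1)C(=O)[O-].[Na+] | starting material
6 | 3,5,6,7,4'-pentamethoxyflavone | COc1ccc(cc1)-c1oc2cc(OC)c(OC)c(OC)c2c(=O)c1OC | intermediate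
7 | 5-hydroxy-3,6,7,4'-tetramethoxyflavone | COc1ccc(cc1)-c1oc2cc(OC)c(OC)c(O)c2c(=O)c1OC | intermediate
8 | 5,7-dihydroxy-3,6,4'-trimethoxyflavone | COc1ccc(cc1)-c1oc2cc(O)c(OC)c(O)c2c(=O)c1OC | intermediate
9 | IBX (2-iodoxybenzoic acid) | O=C1OI(=O)(O)c2ccccc12 | starting material (reagent)
10 | 5-hydroxy-3,6,4'-trimethoxyflavone-7,8-o-quinone | COC1=C(O)C2=C(OC(=C(OC)C2=O)c2ccc(OC)cc2)C(=O)C1=O | intermediate (not isolated)
11 | 5,7,8-trihydroxy-3,6,4'-trimethoxyflavone | COc1ccc(cc1)-c1oc2c(O)c(O)c(OC)c(O)c2c(=O)c1OC | intermediate
12 | isovaleryl chloride | CC(C)CC(=O)Cl | starting material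
13 | 5-hydroxy-3,6,4'-trimethoxyflavone-7,8-diyl diisovalerate | COc1ccc(cc1)-c1oc2c(OC(=O)CC(C)C)c(OC(=O)CC(C)C)c(OC)c(O)c2c(=O)c1OC | intermediate
14 | 5,7,8-trihydroxy-3,6,4'-trimethoxyflavone 8-isovalerate (achiral) | COc1ccc(-c2oc3c(OC(=O)CC(C)C)c(O)c(OC)c(O)c3c(=O)c2OC)cc1 | target

## Totals
Total steps: 7. Longest linear sequence: 7 steps from 1.

## Three steps most likely to fail
1. **Step 4, 7-OMe versus 6-OMe, 3-OMe and 4'-OMe selectivity.**
   - Fallback: carry a 7-OBn group from the start. Benzylate commercial 3-hydroxy-4,5-dimethoxybenzaldehyde and convert it to the phenol by Dakin oxidation. Acylate it as in Steps 1–2 (separating regioisomers), demethylate the 5-OMe with BCl3, and remove the benzyl by hydrogenolysis before IBX.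
2. **Step 5, IBX hydroxylation of the electron-rich, multi-phenol flavone (over-oxidation or an unstable quinone).**
   - Fallback: Duff formylation of 8 (hexamine, TFA) gives the 8-CHO, then Dakin oxidation (H2O2, NaOH) gives catechol 11.
3. **Step 7, selective 7-ester cleavage (loss of both esters or migration).**
   - Fallback: skip diacylation. Benzylate the 7-OH selectively of 11 (BnBr, K2CO3, acetone), acylate 8-OH with isovaleryl chloride/pyridine, then remove the benzyl (H2, Pd/C, EtOAc). Hydrogenolysis leaves the aryl ester intact.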